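**Assumptions.** CIP analysis of the SMILES gives 2S at the flavanone carbon and 2''R in the side chain, which is natural kurarinol. Commercial (+)-limonene oxide is taken as (4R). Only substrates and intermediates are numbered; stock reagents are given by name and SMILES in each step.

## Retrosynthetic overview
1. Target ⇒ global desilylation ⇒ C2–C1' bond made by Rh-catalysed enantioselective 1,4-arylation of an 8-alkylchromone with a 2,4-bis(silyloxy)phenylboronic acid. This sets 2S without a chalcone.
2. Chromone C ring ⇒ 6-endo oxa-Michael closure of an o-hydroxyaryl ynone ⇒ OH-directed formylation of a fully differentiated phloroglucinol.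
3. The A ring is built, not bought. A Danheiser-type benzannulation of a siloxyalkyne with 3-methoxycyclobutenone places the side chain between a free OH and an OTIPS, with OMe para. This fixes the 8-alkyl/7-OH/5-OMe pattern.
4. Siloxyalkyne ⇒ (R)-limonene oxide by ring cleavage. Limonene C4 becomes C2''(R), the aldehyde carbon (limonene C2) becomes arene C8, and the methyl ketone plus MeMgBr gives the carbinol. No lavandulyl electrophile is used.
5. Ring order: A (benzannulation) → C (chromone) → B attached intact.

## Route

**Step 1**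
Reactants: 1, (+)-(4R)-limonene 1,2-oxide (commercial cis/trans mixture)
Product: 2, (3R)-6-oxo-3-(prop-1-en-2-yl)heptanal
Conditions: H5IO6 (1.2 equiv), THF/H2O 4:1, 0 °C → rt
Reagents that add atoms: water, O
Why: One-pot epoxide hydrolysis and Malaprade glycol cleavage converges both epoxide isomers, leaves the isopropenyl group alone, and carries limonene C4 (β, not α, to the aldehyde) through unchanged as the R centre.

**Step 2**
Reactants: 2
Product: 3, (5R)-8,8-dibromo-5-(prop-1-en-2-yl)oct-7-en-2-one
Conditions: CBr4 (2 equiv), PPh3 (4 equiv), Et3N (1 equiv), CH2Cl2, 0 °C, 30 min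
Reagents that add atoms: carbon tetrabromide, BrC(Br)(Br)Br
Why: In this Ramirez dibromo-olefination (Corey–Fuchs stage 1), Ph3P=CBr2 consumes the aldehyde in minutes while the methyl ketone is inert, and the near-neutral medium avoids intramolecular aldol of the 1,6-keto aldehyde.

**Step 3**
Reactants: 3
Product: 4, (5R)-2-methyl-5-(prop-1-en-2-yl)oct-7-yn-2-ol
Conditions: MeMgBr (1.3 equiv), THF, −78 → 0 °C; then n-BuLi (3.2 equiv), −78 → 0 °C; aq NH4Cl
Reagents that add atoms: methylmagnesium bromide, C[Mg]Br
Why: Grignard 1,2-addition to the ketone (the gem-dibromoalkene ignores RMgX) is followed in the same flask by Corey–Fuchs stage 2 (Br/Li exchange, Fritsch–Buttenberg–Wiechell shift), so the former aldehyde carbon becomes the internal alkyne carbon.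

**Step 4**
Reactants: 4
Product: 5, triethyl{[(5R)-2-methyl-5-(prop-1-en-2-yl)oct-7-yn-2-yl]oxy}silane
Conditions: TESOTf (1.3 equiv), 2,6-lutidine (2 equiv), CH2Cl2, −78 → 0 °C
Reagents that add atoms: triethylsilyl triflate, CC[Si](CC)(CC)OS(=O)(=O)C(F)(F)F
Why: Silyl triflate silylation caps the hindered tertiary alcohol so it cannot trap the ketene intermediates of Step 7, and a tertiary OTES survives every later step until fluoride.

**Step 5**
Reactants: 5
Product: 6, triisopropyl{[(4R)-7-methyl-4-(prop-1-en-2-yl)-7-(triethylsilyloxy)oct-1-yn-1-yl]oxy}silane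
Conditions: n-BuLi (1.05 equiv), THF, −78 °C; LiOOt-Bu (from t-BuOOH + LiHMDS), −78 → 0 °C; TIPSOTf (1.3 equiv), −78 → 0 °C
Reagents that add atoms: tert-butyl hydroperoxide, CC(C)(C)OO; triisopropylsilyl triflate, CC(C)[Si](C(C)C)(C(C)C)OS(=O)(=O)C(F)(F)F
Why: Oxenoid oxidation of a lithium acetylide (the acetylide attacks the electrophilic O of LiOOt-Bu) gives the lithium ynolate, which the bulky TIPS electrophile silylates on oxygen, while the unactivated alkene is inert to LiOOt-Bu.

**Step 6**
Reactants: 7, cyclobutane-1,3-dione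
Product: 8, 3-methoxycyclobut-2-en-1-one
Conditions: TMSCHN2 (1.1 equiv), Et2O/MeOH 9:1, 0 °C; bulb-to-bulb distillation
Reagents that add atoms: (trimethylsilyl)diazomethane, C[Si](C)(C)C=[N+]=[N-] (supplies the O-methyl carbon)
Why: Diazoalkane O-methylation of a strongly acidic enol (a vinylogous acid) avoids the acid/alcohol conditions that ring-open this strained β-diketone.

**Step 7 (key step)**
Reactants: 6; 8 (1.5 equiv, added slowly)
Product: 9, 5-methoxy-2-[(2R)-5-methyl-2-(prop-1-en-2-yl)-5-(triethylsilyloxy)hexyl]-3-(triisopropylsilyloxy)phenol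
Conditions: xylenes (0.3 M), reflux (about 140 °C), Ar, 12–24 h
Reagents that add atoms: none (both reactants are fully incorporated)
Why: Proposed new method: this extends the Danheiser benzannulation (known for 3-alkylcyclobutenones plus TIPS-oxyalkynes, giving 2-alkylresorcinol monosilyl ethers) to a 3-alkoxycyclobutenone, in which 4π opening of 8 gives (1-methoxyvinyl)ketene, the nucleophilic alkyl-bearing carbon of 6 attacks the ketene carbonyl carbon in a regiospecific [2+2], and the resulting 2-alkyl-3-siloxy-4-(1-methoxyvinyl)cyclobutenone (a class known to aromatise at ≤100 °C) undergoes 4π opening, 6π closure and tautomerisation, so the chain sits between the new free OH and the OTIPS with OMe para; the higher temperature offsets the vinylogous-ester stabilisation of 8, no stereocentre forms, and C2'' is a spectator because the competing 1,5-enyne Cope needs >250 °C.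

**Step 8**
Reactants: 9
Product: 10, 2-hydroxy-6-methoxy-3-[(2R)-5-methyl-2-(prop-1-en-2-yl)-5-(triethylsilyloxy)hexyl]-4-(triisopropylsilyloxy)benzaldehyde
Conditions: MgCl2 (3 equiv), Et3N (5 equiv), (CH2O)n (8 equiv), THF, reflux
Reagents that add atoms: paraformaldehyde (formaldehyde), C=O
Why: In the Casnati–Skattebøl ortho-formylation the magnesium phenoxide delivers CH2O only ortho to the free OH, only one such position is open, and the non-acidic conditions spare the silyl ethers and the alkene.

**Step 9**
Reactants: 10
Product: 11, 1-{2-hydroxy-6-methoxy-3-[(2R)-5-methyl-2-(prop-1-en-2-yl)-5-(triethylsilyloxy)hexyl]-4-(triisopropylsilyloxy)phenyl}prop-2-yn-1-ol (carbinol epimers, used crude)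
Conditions: HC≡CMgBr (3.5 equiv), THF, −20 → 0 °C; pH 7 buffer
Reagents that add atoms: ethynylmagnesium bromide, C#C[Mg]Br
Why: This is a Grignard 1,2-addition in which the first equivalent deprotonates the phenol, the new carbinol centre is erased in Step 10, and the neutral work-up avoids o-quinone methide formation.

**Step 10**
Reactants: 11
Product: 12, 5-methoxy-8-[(2R)-5-methyl-2-(prop-1-en-2-yl)-5-(triethylsilyloxy)hexyl]-7-(triisopropylsilyloxy)-4H-chromen-4-one
Conditions: activated MnO2 (20 equiv), CH2Cl2, rt; filter; DMAP (20 mol %), CH2Cl2, rt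
Reagents that add atoms: none
Why: Benzylic/propargylic MnO2 oxidation gives the o-hydroxyaryl terminal ynone, and nucleophile-catalysed 6-endo-dig oxa-Michael addition at the unsubstituted β-carbon closes the C ring.

**Step 11**
Reactants: 13, 4-bromoresorcinol
Product: 14, 1-bromo-2,4-bis(tert-butyldimethylsilyloxy)benzene
Conditions: TBSCl (2.5 equiv), imidazole (5 equiv), DMF, rt
Reagents that add atoms: tert-butyldimethylsilyl chloride, CC(C)(C)[Si](C)(C)Cl
Why: Standard imidazole-promoted phenol silylation is used, with TBS chosen so that every protecting group in the molecule leaves with one fluoride treatment.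

**Step 12**
Reactants: 14
Product: 15, [2,4-bis(tert-butyldimethylsilyloxy)phenyl]boronic acid
Conditions: B(Oi-Pr)3 (1.5 equiv) present, n-BuLi (1.1 equiv) added dropwise, THF/toluene, −78 °C; aq NH4Cl
Reagents that add atoms: triisopropyl borate, CC(C)OB(OC(C)C)OC(C)C; water, O
Why: Br/Li exchange with in-situ borate quench captures the aryllithium before the ortho O→C silyl shift (retro-Brook) can occur, and mild hydrolysis frees the boronic acid.

**Step 13**
Reactants: 12; 15 (3 equiv, in portions)
Product: 16, (2S)-2-[2,4-bis(tert-butyldimethylsilyloxy)phenyl]-5-methoxy-8-[(2R)-5-methyl-2-(prop-1-en-2-yl)-5-(triethylsilyloxy)hexyl]-7-(triisopropylsilyloxy)-2,3-dihydro-4H-chromen-4-one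
Conditions: preformed [Rh(OH)((S)-MeO-F12-BIPHEP)]2 (3 mol % Rh), toluene/H2O 20:1, 25–35 °C, no added base
Reagents that add atoms: none beyond 15 (water supplies only H)
Why: In this Hayashi–Miyaura asymmetric 1,4-addition to a chromone, the aryl–Rh species carborhodates C2=C3 from the C2 Re face (the same sense as (S)-biaryl bisphosphines giving (S)-3-arylcyclohexanones, which maps onto 2S), control is by catalyst and independent of remote C2'', fast protonolysis at rt prevents retro-oxa-Michael, and any 2R epimer is a separable diastereomer.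

**Step 14**
Reactants: 16
Product: 17, (2S)-2-(2,4-dihydroxyphenyl)-7-hydroxy-8-[(2R)-5-hydroxy-5-methyl-2-(prop-1-en-2-yl)hexyl]-5-methoxy-2,3-dihydro-4H-chromen-4-one (target)
Conditions: HF·pyridine (excess), pyridine, THF, 0 °C → rt (plastic vessel); pH 7 buffer
Reagents that add atoms: none
Why: Buffered fluoride global desilylation removes the aryl TIPS, both aryl TBS groups and the tertiary TES without generating phenoxide (so no chalcone ring-opening or C2 racemisation), and it is too weakly acidic to ionise the tertiary alcohol or cyclise 7-OH onto the isopropenyl group.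

## Compound list
1 | (+)-(4R)-limonene 1,2-oxide (cis/trans) | CC12OC1C[C@@H](CC2)C(C)=C | starting material
2 | (3R)-6-oxo-3-(prop-1-en-2-yl)heptanal | O=CC[C@@H](CCC(C)=O)C(C)=C | intermediate
3 | (5R)-8,8-dibromo-5-(prop-1-en-2-yl)oct-7-en-2-one | BrC(Br)=CC[C@@H](CCC(C)=O)C(C)=C | intermediate
4 | (5R)-2-methyl-5-(prop-1-en-2-yl)oct-7-yn-2-ol | C#CC[C@@H](CCC(C)(C)O)C(C)=C | intermediate
5 | TES ether of 4 | C#CC[C@@H](CCC(C)(C)O[Si](CC)(CC)CC)C(C)=C | intermediate
6 | (4R)-TIPS ynol ether | CC(C)[Si](OC#CC[C@@H](CCC(C)(C)O[Si](CC)(CC)CC)C(C)=C)(C(C)C)C(C)C | intermediate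
7 | cyclobutane-1,3-dione | O=C1CC(=O)C1 | starting material
8 | 3-methoxycyclobut-2-en-1-one | COC1=CC(=O)C1 | intermediate
9 | differentiated 2-alkylphloroglucinol (free OH / OTIPS / OMe) | COc1cc(O)c(C[C@@H](CCC(C)(C)O[Si](CC)(CC)CC)C(C)=C)c(O[Si](C(C)C)(C(C)C)C(C)C)c1 | intermediate
10 | salicylaldehyde | COc1cc(O[Si](C(C)C)(C(C)C)C(C)C)c(C[C@@H](CCC(C)(C)O[Si](CC)(CC)CC)C(C)=C)c(O)c1C=O | intermediate
11 | propargylic alcohol (carbinol epimers) | COc1cc(O[Si](C(C)C)(C(C)C)C(C)C)c(C[C@@H](CCC(C)(C)O[Si](CC)(CC)CC)C(C)=C)c(O)c1C(O)C#C | intermediate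
12 | 8-alkyl-5-methoxy-7-TIPSO-chromone | COc1cc(O[Si](C(C)C)(C(C)C)C(C)C)c(C[C@@H](CCC(C)(C)O[Si](CC)(CC)CC)C(C)=C)c2occc(=O)c12 | intermediate
13 | 4-bromoresorcinol | Oc1ccc(Br)c(O)c1 | starting material
14 | 1-bromo-2,4-bis(TBSO)benzene | CC(C)(C)[Si](C)(C)Oc1ccc(Br)c(O[Si](C)(C)C(C)(C)C)c1 | intermediate
15 | [2,4-bis(TBSO)phenyl]boronic acid | OB(O)c1ccc(O[Si](C)(C)C(C)(C)C)cc1O[Si](C)(C)C(C)(C)C | intermediate
16 | (2S,2''R) fully silylated flavanone | COc1cc(O[Si](C(C)C)(C(C)C)C(C)C)c(C[C@@H](CCC(C)(C)O[Si](CC)(CC)CC)C(C)=C)c2O[C@H](c3ccc(O[Si](C)(C)C(C)(C)C)cc3O[Si](C)(C)C(C)(C)C)CC(=O)c12 | intermediate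
17 | (2S,2''R)-kurarinol, CID44563198 | C=C(C)[C@H](CCC(C)(C)O)Cc1c(O)cc(OC)c2c1O[C@H](c1ccc(O)cc1O)CC2=O | target

## Summary
**Total steps:** 14.

**Longest linear sequence:** 11 steps (1→2→3→4→5→6→9→10→11→12→16→17).

**Three steps most likely to fail, each with one fallback:**

1. **Step 7, benzannulation with a 3-alkoxycyclobutenone.** The ring opening of 8 may be sluggish, the ketene may dimerise, or it may acylate phenol 9.
   - Fallback: reach the same 4-(1-methoxyvinyl)cyclobutenone without a free vinylketene.
   - A [2+2] of 6 with dichloroketene, then Zn mono-dechlorination, gives the 4-chlorocyclobutenone.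
   - Stille coupling with tributyl(1-methoxyvinyl)stannane and aromatisation at 100 °C then follow (a cross-coupling-based phenol synthesis).
2. **Step 13, 1,4-arylation.** The boronic acid is ortho-silyloxy-substituted and prone to protodeboronation, and the chromone is electron-rich.
   - Fallback: form C2–H instead of C2–C.
   - Add the lithium acetylide of 1-ethynyl-2,4-bis(TBSO)benzene to aldehyde 10, then oxidise and cyclise to the flavone.
   - Set C2 by CuH/chiral bisphosphine asymmetric conjugate reduction. The C2 epimers are diastereomers, so they can be separated.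
3. **Step 5, acetylide oxidation and O-silylation.**
   - Fallback: reach the same ynolate by Kowalski ester homologation.
   - Oxidise 2 to the methyl ester, add MeMgBr to the ketone at −78 °C, and protect as the TES ether.
   - Treat with LiCHBr2, then base and n-BuLi, to give the rearranged ynolate, and trap it with TIPSCl to give 6.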